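**Strategy.** Everything rests on disconnecting ring B, the hydroquinone made of C3a, C4(OH), C5, C6(H), C7(OH) and C7a that shares its C3a–C7a edge with the dihydrofuran. A Dötz benzannulation builds this ring in one operation onto the enol-ether C=C of a stereodefined trans-2,3-diaryl-2,3-dihydrofuran: the carbene carbon becomes C7, one CO becomes C4, and 3,3-diethoxypropyne supplies C5 (with the acetal that later anchors the chromone) and C6, forming C6–C7, C4–C5 and C3a–C4. The precursor is the pentacarbonylchromium methoxycarbene at C5 of the (2S,3R)-dihydrofuran, whose phenols are TIPS ethers so that only C5 is lithiated. Both stereocentres come from an anti-selective asymmetric allylboration.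

Key step: step 8

Abbreviations: TIPS = triisopropylsilyl; MOM = methoxymethyl; pin = pinacolato; Ar1 = 4-(TIPS-oxy)phenyl; Ar2 = 3,5-bis(TIPS-oxy)phenyl.

Remark: the sense of induction in step 4 is taken from the accepted model for this acid class (the (R) acid attacks the aldehyde Re face); were it reversed for boronate 7, the (R) acid would be used.

**Step 1**
Reactants: 1 3,5-dihydroxybenzaldehyde
Product: 2 3,5-bis(triisopropylsilyloxy)benzaldehyde
Conditions: i-Pr3SiCl (2.3 equiv), imidazole, DMF, rt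
Reagents that add atoms: chlorotriisopropylsilane, CC(C)[Si](Cl)(C(C)C)C(C)C
Why: Imidazole-promoted O-silylation of both phenols; the bulky TIPS ethers are chosen because they neither direct nor suffer metalation by t-BuLi in step 7 and last until the final fluoride step.

**Step 2**
Reactants: 3 4-ethenylphenyl acetate
Product: 5 triisopropyl(4-ethenylphenoxy)silane, via 4-ethenylphenol 4 (not isolated)
Conditions: K2CO3 (cat.), MeOH, 0 °C; extractive work-up; crude phenol, i-Pr3SiCl, imidazole, DMF, rt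
Reagents that add atoms: chlorotriisopropylsilane, CC(C)[Si](Cl)(C(C)C)C(C)C
Why: Methoxide-catalysed transesterification frees the polymerisation-prone phenol, which is silylated at once (deacetylation followed by silyl ether formation).

**Step 3**
Reactants: 5 triisopropyl(4-ethenylphenoxy)silane; 6 2-allyl-4,4,5,5-tetramethyl-1,3,2-dioxaborolane
Product: 7 (E)-4,4,5,5-tetramethyl-2-{3-[4-(triisopropylsilyloxy)phenyl]prop-2-en-1-yl}-1,3,2-dioxaborolane
Conditions: 6 (2.5 equiv), second-generation Grubbs catalyst RuCl2(=CHPh)(PCy3)(H2IMes) (3 mol%), CH2Cl2, 40 °C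
Reagents that add atoms: none
Why: Olefin cross-metathesis of a styrene with excess allylboronate, driven by loss of ethene, should give the thermodynamically favoured E-cinnamylboronate that step 4 needs for anti selectivity.

**Step 4**
Reactants: 2 3,5-bis(triisopropylsilyloxy)benzaldehyde; 7 the (E)-cinnamylboronate
Product: 9 (1S,2R)-1-Ar2-2-Ar1-but-3-en-1-ol, via pinacol borate ester 8 (not isolated)
Conditions: (S)-TRIP [(S)-3,3′-bis(2,4,6-triisopropylphenyl)-1,1′-binaphthyl-2,2′-diyl hydrogen phosphate] (5 mol%), toluene, 4 Å MS, −30 °C to rt; aq. NaHCO3 work-up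
Reagents that add atoms: none
Why: Chiral-phosphoric-acid-catalysed allylboration through a closed Zimmerman–Traxler chair, in which the E geometry of 7 fixes the anti relationship (C2 = R) and the (S) acid, hydrogen-bonded to the boronate oxygen and the formyl hydrogen, is expected to expose the aldehyde Si face (C1 = S).

**Step 5**
Reactants: 9 (1S,2R)-1-Ar2-2-Ar1-but-3-en-1-ol
Product: 10 (3R,4S)-4-Ar2-4-(ethenyloxy)-3-Ar1-but-1-ene
Conditions: vinyl acetate (4 equiv), [Ir(cod)Cl]2 (2 mol%), Na2CO3 (0.6 equiv), toluene, 100 °C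
Reagents that add atoms: vinyl acetate, C=COC(C)=O
Why: Iridium-catalysed transfer vinylation of a secondary alcohol (alkoxide addition to coordinated vinyl acetate, loss of acetate) forms the O–vinyl bond without touching the C–O stereocentre.

**Step 6**
Reactants: 10 the vinyl ether
Product: 11 (2S,3R)-2-Ar2-3-Ar1-2,3-dihydrofuran (trans)
Conditions: second-generation Grubbs catalyst RuCl2(=CHPh)(PCy3)(H2IMes) (5 mol%), 1,4-benzoquinone (10 mol%), toluene, 70 °C
Reagents that add atoms: none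
Why: Ring-closing enol ether–olefin metathesis initiates at the monosubstituted alkene and closes the five-membered cyclic enol ether with loss of ethene, benzoquinone suppressing ruthenium hydride double-bond migration; neither stereocentre is involved.

**Step 7**
Reactants: 11 (2S,3R)-2-Ar2-3-Ar1-2,3-dihydrofuran
Product: 14 pentacarbonyl{methoxy[(2S,3R)-2-Ar2-3-Ar1-2,3-dihydrofuran-5-yl]methylidene}chromium, via 5-lithiodihydrofuran 12 (not isolated), via lithium acylchromate 13 (not isolated)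
Conditions: t-BuLi (1.5 equiv), THF, −78 to −20 °C; Cr(CO)6, THF, 0 °C to rt; evaporate; Me3OBF4, CH2Cl2/H2O, 0 °C
Reagents that add atoms: hexacarbonylchromium, O=C=[Cr](=C=O)(=C=O)(=C=O)(=C=O)=C=O; trimethyloxonium tetrafluoroborate, C[O+](C)C.F[B-](F)(F)F
Why: Oxygen-directed α-lithiation of the cyclic enol ether at C5, addition of the vinyllithium to a CO ligand and O-methylation of the acylchromate (Fischer carbene synthesis); the TIPS ethers offer no ortho-directing or acidic site, so the sp2 C5–H next to the ring oxygen should be the kinetically preferred position.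

**Step 8**
Reactants: 14 the dihydrofuranyl(methoxy)carbene complex; 15 3,3-diethoxyprop-1-yne
Product: 17 (2S,3S)-2-Ar2-5-(diethoxymethyl)-7-methoxy-3-Ar1-2,3-dihydro-1-benzofuran-4-ol, via tricarbonylchromium arene complex 16 (not isolated)
Conditions: 15 (2 equiv), THF (0.05 M), 55 °C, argon; then air, Et2O, rt
Reagents that add atoms: none
Why: Thermal loss of one CO from 14 lets the alkyne coordinate and insert into the Cr=C bond with its unsubstituted terminus at the carbene carbon (C6–C7), CO insertion then gives a chromium-bound dienylketene (C4–C5), and 6π electrocyclisation onto the enol-ether β-carbon (C3a–C4) followed by tautomerisation delivers the phenol as its Cr(CO)3 complex 16, which air demetalates. The closest known reaction type is the Dötz benzannulation of 2-oxacycloalkenyl (dihydropyranyl and glycal-derived) alkoxycarbene complexes with terminal alkynes. Ring B is closed by a disrotatory 6π electrocyclic ring closure of the ketene onto C3a and is then aromatised by enolisation. No stereocentre is formed: C2 and C3 lie outside the reacting π system, and C3 merely changes its descriptor from R to S because C3a gains priority. The step needs the acetal-bearing carbon to end up next to the CO-derived C4, which the steric preference of terminal alkynes (larger substituent beside the new hydroxyl) secures, and it needs CO insertion to beat cyclopentannulation, which alkoxy(alkenyl)carbenes in THF favour.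

**Step 9**
Reactants: 17 the 4-hydroxy-7-methoxy acetal
Product: 20 (2S,3S)-2-Ar2-4,7-dihydroxy-3-Ar1-2,3-dihydro-1-benzofuran-5-carbaldehyde, via quinone acetal 18 (not isolated), via hydroquinone acetal 19 (not isolated)
Conditions: PhI(OAc)2 (1.1 equiv), MeCN/H2O (4:1), 0 °C; aq. Na2S2O4, EtOAc; then 1 M HCl, THF, rt
Reagents that add atoms: water, O
Why: Hypervalent-iodine oxidative O-demethylation of the 4-methoxyphenol (water adds at C7, methanol leaves) gives the p-quinone, dithionite reduces it at once, and dilute acid hydrolyses the ortho-hydroxyaryl acetal; the quinone is kept cold and free of base so that its benzylic C3–H cannot tautomerise toward the benzofuran.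

**Step 10**
Reactants: 20 the hydroquinone aldehyde
Product: 21 (2S,3S)-2-Ar2-4,7-bis(methoxymethoxy)-3-Ar1-2,3-dihydro-1-benzofuran-5-carbaldehyde
Conditions: MeOCH2Cl (4 equiv), i-Pr2NEt (6 equiv), Bu4NI (cat.), CH2Cl2, 0 to 40 °C
Reagents that add atoms: chloromethyl methyl ether, COCCl
Why: O-Alkylation of both phenols (Williamson-type); MOM ethers are chosen because they resist LiN(SiMe3)2 and cannot migrate to the aldolate oxygen in step 15.

**Step 11**
Reactants: 22 2-methylbenzene-1,3-diol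
Product: 23 1,3-bis(methoxymethoxy)-2-methylbenzene
Conditions: MeOCH2Cl (2.5 equiv), i-Pr2NEt, CH2Cl2, 0 °C to rt
Reagents that add atoms: chloromethyl methyl ether, COCCl
Why: Routine O-alkylation of both phenols (Williamson-type).

**Step 12**
Reactants: 23 1,3-bis(methoxymethoxy)-2-methylbenzene
Product: 25 3,5-bis(methoxymethoxy)-4-methylphenol, via arylboronate 24 (not isolated)
Conditions: B2pin2 (0.7 equiv), [Ir(OMe)(cod)]2 (1.5 mol%), 4,4′-di-tert-butyl-2,2′-bipyridine (3 mol%), THF, 80 °C; then 30% H2O2, aq. NaOH, 0 °C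
Reagents that add atoms: hydrogen peroxide, OO; bis(pinacolato)diboron, CC1(C)OB(B2OC(C)(C)C(C)(C)O2)OC1(C)C (its boron stays only in 24)
Why: Sterically governed iridium-catalysed C–H borylation attacks the only C–H not flanked by a substituent (para to the methyl) and oxidation of the C–B bond gives the phenol, whose symmetry later makes the 6-methyl (not 8-methyl) chromone unambiguous.

**Step 13**
Reactants: 25 3,5-bis(methoxymethoxy)-4-methylphenol
Product: 26 2-bromo-3,5-bis(methoxymethoxy)-4-methylphenol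
Conditions: N-bromosuccinimide (1.0 equiv), CH2Cl2, −40 to 0 °C
Reagents that add atoms: N-bromosuccinimide, O=C1CCC(=O)N1Br
Why: Electrophilic aromatic bromination; the two open positions are equivalent and both ortho to the hydroxyl, so only one monobromide can form.

**Step 14**
Reactants: 26 the bromophenol; 27 N,2-dimethoxy-N-methylacetamide
Product: 29 1-[6-hydroxy-2,4-bis(methoxymethoxy)-3-methylphenyl]-2-methoxyethan-1-one, via dilithiated phenoxide 28 (not isolated)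
Conditions: n-BuLi (2.2 equiv), THF, −78 °C; 27 (1.3 equiv), −78 to 0 °C; aq. NH4Cl
Reagents that add atoms: none
Why: Deprotonation of the phenol and bromine–lithium exchange give an aryllithium flanked by OLi and a chelating MOM ether, whose acylation by the Weinreb amide stops at the ketone (Weinreb ketone synthesis) and leaves free exactly the hydroxyl that becomes the pyranone oxygen.

**Step 15**
Reactants: 21 the bis-MOM aldehyde; 29 the ring A ω-methoxyacetophenone
Product: 30 3-[(2S,3S)-2-Ar2-4,7-bis(methoxymethoxy)-3-Ar1-2,3-dihydro-1-benzofuran-5-yl]-3-hydroxy-1-[6-hydroxy-2,4-bis(methoxymethoxy)-3-methylphenyl]-2-methoxypropan-1-one (mixture of diastereomers at the two chain carbons)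
Conditions: 29 (1.3 equiv), LiN(SiMe3)2 (2.8 equiv), THF, −78 °C; 21, −78 °C; AcOH quench
Reagents that add atoms: none
Why: Aldol addition of the phenoxide–enolate dianion of the ketone to the aldehyde; the two new chain stereocentres are left uncontrolled because step 16 destroys both.

**Step 16**
Reactants: 30 the aldol adduct
Product: 32 2-[(2S,3S)-2-Ar2-4,7-bis(methoxymethoxy)-3-Ar1-2,3-dihydro-1-benzofuran-5-yl]-3-methoxy-5,7-bis(methoxymethoxy)-6-methyl-4H-chromen-4-one, via 1,3-diketone 31 (not isolated)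
Conditions: Dess–Martin periodinane (1.5 equiv), CH2Cl2, 0 °C to rt; aq. Na2S2O3/NaHCO3 wash; crude diketone, NaOAc, AcOH, 90 °C
Reagents that add atoms: none
Why: Dess–Martin oxidation gives the 2-methoxy-1,3-diketone and buffered acetic acid effects its cyclodehydration through the only free ortho hydroxyl (the chromone closure used after Baker–Venkataraman rearrangements), so the pyranone oxygen is fixed para to the methyl group before any MOM ether is lost.

**Step 17**
Reactants: 32 the fully protected flavone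
Product: 33 2-[(2S,3S)-2-Ar2-4,7-dihydroxy-3-Ar1-2,3-dihydro-1-benzofuran-5-yl]-5,7-dihydroxy-3-methoxy-6-methyl-4H-chromen-4-one
Conditions: conc. HCl, MeOH/THF (1:1), 50 °C, argon
Reagents that add atoms: none
Why: Acid-catalysed methanolysis of the four aryl MOM acetals, conditions under which aryl TIPS ethers, the 3-methoxy group and the dihydrobenzofuran are expected to survive (any partial silyl loss is harmless before step 18).

**Step 18**
Reactants: 33 the tris-TIPS flavone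
Product: 34 2-[(2S,3S)-2-(3,5-dihydroxyphenyl)-4,7-dihydroxy-3-(4-hydroxyphenyl)-2,3-dihydro-1-benzofuran-5-yl]-5,7-dihydroxy-3-methoxy-6-methyl-4H-chromen-4-one
Conditions: HF·pyridine, pyridine/THF, 0 °C to rt, argon
Reagents that add atoms: none
Why: Fluoride-driven cleavage of the three aryl O–Si bonds under mildly acidic conditions, which avoids phenoxide formation and air oxidation of the hydroquinone.

**Compound list**

1 | 3,5-dihydroxybenzaldehyde | O=Cc1cc(O)cc(O)c1 | starting material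
2 | 3,5-bis(triisopropylsilyloxy)benzaldehyde | O=Cc1cc(O[Si](C(C)C)(C(C)C)C(C)C)cc(O[Si](C(C)C)(C(C)C)C(C)C)c1 | intermediate
3 | 4-ethenylphenyl acetate | C=Cc1ccc(OC(C)=O)cc1 | starting material
4 | 4-ethenylphenol (not isolated) | C=Cc1ccc(O)cc1 | intermediate
5 | triisopropyl(4-ethenylphenoxy)silane | C=Cc1ccc(O[Si](C(C)C)(C(C)C)C(C)C)cc1 | intermediate
6 | 2-allyl-4,4,5,5-tetramethyl-1,3,2-dioxaborolane | C=CCB1OC(C)(C)C(C)(C)O1 | starting material
7 | (E)-4,4,5,5-tetramethyl-2-{3-[4-(triisopropylsilyloxy)phenyl]prop-2-en-1-yl}-1,3,2-dioxaborolane | CC1(C)OB(C/C=C/c2ccc(O[Si](C(C)C)(C(C)C)C(C)C)cc2)OC1(C)C | intermediate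
8 | pinacol borate ester of 9, O–B(pin) (not isolated) | C=C[C@H](c1ccc(O[Si](C(C)C)(C(C)C)C(C)C)cc1)[C@@H](c1cc(O[Si](C(C)C)(C(C)C)C(C)C)cc(O[Si](C(C)C)(C(C)C)C(C)C)c1)OB1OC(C)(C)C(C)(C)O1 | intermediate
9 | (1S,2R)-1-[3,5-bis(triisopropylsilyloxy)phenyl]-2-[4-(triisopropylsilyloxy)phenyl]but-3-en-1-ol | C=C[C@H](c1ccc(O[Si](C(C)C)(C(C)C)C(C)C)cc1)[C@@H](c1cc(O[Si](C(C)C)(C(C)C)C(C)C)cc(O[Si](C(C)C)(C(C)C)C(C)C)c1)O | intermediate
10 | (3R,4S)-4-[3,5-bis(triisopropylsilyloxy)phenyl]-4-(ethenyloxy)-3-[4-(triisopropylsilyloxy)phenyl]but-1-ene | C=C[C@H](c1ccc(O[Si](C(C)C)(C(C)C)C(C)C)cc1)[C@@H](c1cc(O[Si](C(C)C)(C(C)C)C(C)C)cc(O[Si](C(C)C)(C(C)C)C(C)C)c1)OC=C | intermediate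
11 | (2S,3R)-2-[3,5-bis(triisopropylsilyloxy)phenyl]-3-[4-(triisopropylsilyloxy)phenyl]-2,3-dihydrofuran | C1=C[C@H](c2ccc(O[Si](C(C)C)(C(C)C)C(C)C)cc2)[C@@H](c2cc(O[Si](C(C)C)(C(C)C)C(C)C)cc(O[Si](C(C)C)(C(C)C)C(C)C)c2)O1 | intermediate
12 | 5-lithio derivative of 11 (not isolated) | [Li]C1=C[C@H](c2ccc(O[Si](C(C)C)(C(C)C)C(C)C)cc2)[C@@H](c2cc(O[Si](C(C)C)(C(C)C)C(C)C)cc(O[Si](C(C)C)(C(C)C)C(C)C)c2)O1 | intermediate
13 | lithium pentacarbonyl{[(2S,3R)-2-Ar2-3-Ar1-2,3-dihydrofuran-5-yl]oxidomethylidene}chromate (not isolated) | [Li+].[O-]C(=[Cr](=C=O)(=C=O)(=C=O)(=C=O)=C=O)C1=C[C@H](c2ccc(O[Si](C(C)C)(C(C)C)C(C)C)cc2)[C@@H](c2cc(O[Si](C(C)C)(C(C)C)C(C)C)cc(O[Si](C(C)C)(C(C)C)C(C)C)c2)O1 | intermediate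
14 | pentacarbonyl{methoxy[(2S,3R)-2-[3,5-bis(triisopropylsilyloxy)phenyl]-3-[4-(triisopropylsilyloxy)phenyl]-2,3-dihydrofuran-5-yl]methylidene}chromium | COC(=[Cr](=C=O)(=C=O)(=C=O)(=C=O)=C=O)C1=C[C@H](c2ccc(O[Si](C(C)C)(C(C)C)C(C)C)cc2)[C@@H](c2cc(O[Si](C(C)C)(C(C)C)C(C)C)cc(O[Si](C(C)C)(C(C)C)C(C)C)c2)O1 | intermediate
15 | 3,3-diethoxyprop-1-yne | C#CC(OCC)OCC | starting material
16 | tricarbonyl(η6-17)chromium, Cr(CO)3 bound to ring B (not isolated; arene and metal fragment written dot-separated) | CCOC(OCC)c1cc(OC)c2c(c1O)[C@H](c1ccc(O[Si](C(C)C)(C(C)C)C(C)C)cc1)[C@@H](c1cc(O[Si](C(C)C)(C(C)C)C(C)C)cc(O[Si](C(C)C)(C(C)C)C(C)C)c1)O2.O=C=[Cr](=C=O)=C=O | intermediate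
17 | (2S,3S)-2-[3,5-bis(triisopropylsilyloxy)phenyl]-5-(diethoxymethyl)-7-methoxy-3-[4-(triisopropylsilyloxy)phenyl]-2,3-dihydro-1-benzofuran-4-ol | CCOC(OCC)c1cc(OC)c2c(c1O)[C@H](c1ccc(O[Si](C(C)C)(C(C)C)C(C)C)cc1)[C@@H](c1cc(O[Si](C(C)C)(C(C)C)C(C)C)cc(O[Si](C(C)C)(C(C)C)C(C)C)c1)O2 | intermediate
18 | (2S,3S)-2-Ar2-5-(diethoxymethyl)-3-Ar1-2,3-dihydro-1-benzofuran-4,7-dione (not isolated) | CCOC(OCC)C1=CC(=O)C2=C(C1=O)[C@H](c1ccc(O[Si](C(C)C)(C(C)C)C(C)C)cc1)[C@@H](c1cc(O[Si](C(C)C)(C(C)C)C(C)C)cc(O[Si](C(C)C)(C(C)C)C(C)C)c1)O2 | intermediate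
19 | (2S,3S)-2-Ar2-5-(diethoxymethyl)-3-Ar1-2,3-dihydro-1-benzofuran-4,7-diol (not isolated) | CCOC(OCC)c1cc(O)c2c(c1O)[C@H](c1ccc(O[Si](C(C)C)(C(C)C)C(C)C)cc1)[C@@H](c1cc(O[Si](C(C)C)(C(C)C)C(C)C)cc(O[Si](C(C)C)(C(C)C)C(C)C)c1)O2 | intermediate
20 | (2S,3S)-2-[3,5-bis(triisopropylsilyloxy)phenyl]-4,7-dihydroxy-3-[4-(triisopropylsilyloxy)phenyl]-2,3-dihydro-1-benzofuran-5-carbaldehyde | O=Cc1cc(O)c2c(c1O)[C@H](c1ccc(O[Si](C(C)C)(C(C)C)C(C)C)cc1)[C@@H](c1cc(O[Si](C(C)C)(C(C)C)C(C)C)cc(O[Si](C(C)C)(C(C)C)C(C)C)c1)O2 | intermediate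
21 | (2S,3S)-2-[3,5-bis(triisopropylsilyloxy)phenyl]-4,7-bis(methoxymethoxy)-3-[4-(triisopropylsilyloxy)phenyl]-2,3-dihydro-1-benzofuran-5-carbaldehyde | O=Cc1cc(OCOC)c2c(c1OCOC)[C@H](c1ccc(O[Si](C(C)C)(C(C)C)C(C)C)cc1)[C@@H](c1cc(O[Si](C(C)C)(C(C)C)C(C)C)cc(O[Si](C(C)C)(C(C)C)C(C)C)c1)O2 | intermediate
22 | 2-methylbenzene-1,3-diol | Cc1c(O)cccc1O | starting material
23 | 1,3-bis(methoxymethoxy)-2-methylbenzene | COCOc1cccc(OCOC)c1C | intermediate
24 | 2-[3,5-bis(methoxymethoxy)-4-methylphenyl]-4,4,5,5-tetramethyl-1,3,2-dioxaborolane (not isolated) | COCOc1cc(B2OC(C)(C)C(C)(C)O2)cc(OCOC)c1C | intermediate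
25 | 3,5-bis(methoxymethoxy)-4-methylphenol | Oc1cc(OCOC)c(C)c(OCOC)c1 | intermediate
26 | 2-bromo-3,5-bis(methoxymethoxy)-4-methylphenol | Oc1cc(OCOC)c(C)c(OCOC)c1Br | intermediate
27 | N,2-dimethoxy-N-methylacetamide | COCC(=O)N(C)OC | starting material
28 | lithium 2-lithio-3,5-bis(methoxymethoxy)-4-methylphenoxide (not isolated) | [Li]Oc1cc(OCOC)c(C)c(OCOC)c1[Li] | intermediate
29 | 1-[6-hydroxy-2,4-bis(methoxymethoxy)-3-methylphenyl]-2-methoxyethan-1-one | COCC(=O)c1c(O)cc(OCOC)c(C)c1OCOC | intermediate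
30 | aldol adduct: 3-hydroxy-2-methoxy-1-(ring A aryl)-3-(ring B dihydrobenzofuran-5-yl)propan-1-one, diastereomer mixture at the chain carbons | COC(C(O)c1cc(OCOC)c2c(c1OCOC)[C@H](c1ccc(O[Si](C(C)C)(C(C)C)C(C)C)cc1)[C@@H](c1cc(O[Si](C(C)C)(C(C)C)C(C)C)cc(O[Si](C(C)C)(C(C)C)C(C)C)c1)O2)C(=O)c1c(O)cc(OCOC)c(C)c1OCOC | intermediate
31 | 2-methoxy-1-(ring A aryl)-3-(ring B dihydrobenzofuran-5-yl)propane-1,3-dione (not isolated) | COC(C(=O)c1cc(OCOC)c2c(c1OCOC)[C@H](c1ccc(O[Si](C(C)C)(C(C)C)C(C)C)cc1)[C@@H](c1cc(O[Si](C(C)C)(C(C)C)C(C)C)cc(O[Si](C(C)C)(C(C)C)C(C)C)c1)O2)C(=O)c1c(O)cc(OCOC)c(C)c1OCOC | intermediate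
32 | 2-[(2S,3S)-2-[3,5-bis(triisopropylsilyloxy)phenyl]-4,7-bis(methoxymethoxy)-3-[4-(triisopropylsilyloxy)phenyl]-2,3-dihydro-1-benzofuran-5-yl]-3-methoxy-5,7-bis(methoxymethoxy)-6-methyl-4H-chromen-4-one | COc1c(-c2cc(OCOC)c3c(c2OCOC)[C@H](c2ccc(O[Si](C(C)C)(C(C)C)C(C)C)cc2)[C@@H](c2cc(O[Si](C(C)C)(C(C)C)C(C)C)cc(O[Si](C(C)C)(C(C)C)C(C)C)c2)O3)oc2cc(OCOC)c(C)c(OCOC)c2c1=O | intermediate
33 | 2-[(2S,3S)-2-[3,5-bis(triisopropylsilyloxy)phenyl]-4,7-dihydroxy-3-[4-(triisopropylsilyloxy)phenyl]-2,3-dihydro-1-benzofuran-5-yl]-5,7-dihydroxy-3-methoxy-6-methyl-4H-chromen-4-one | COc1c(-c2cc(O)c3c(c2O)[C@H](c2ccc(O[Si](C(C)C)(C(C)C)C(C)C)cc2)[C@@H](c2cc(O[Si](C(C)C)(C(C)C)C(C)C)cc(O[Si](C(C)C)(C(C)C)C(C)C)c2)O3)oc2cc(O)c(C)c(O)c2c1=O | intermediate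
34 | 2-[(2S,3S)-2-(3,5-dihydroxyphenyl)-4,7-dihydroxy-3-(4-hydroxyphenyl)-2,3-dihydro-1-benzofuran-5-yl]-5,7-dihydroxy-3-methoxy-6-methyl-4H-chromen-4-one | COc1c(-c2cc(O)c3c(c2O)[C@H](c2ccc(O)cc2)[C@@H](c2cc(O)cc(O)c2)O3)oc2cc(O)c(C)c(O)c2c1=O | target

**Totals.** Total step count: 18. Longest linear sequence: 13 steps (steps 2–10 and 15–18, from 3).

**Steps most likely to fail**

1. Step 7. What may go wrong: t-BuLi removes the benzylic C2–H or the benzylic/allylic C3–H instead of the vinylic C5–H, which would open the ring or scramble C3. The fallback sets out from 11 and comes back at 12. Benzenesulfinic acid is added across the enol ether (PhSO2H, CH2Cl2, rt) to give the (4R,5S)-5-Ar2-4-Ar1-2-(phenylsulfonyl)tetrahydrofuran F1. The now far more acidic sulfonyl-bearing carbon is deprotonated with LDA at −78 °C and trapped with Bu3SnCl to give the α-stannyl sulfone F2. On warming with i-Pr2NEt this loses benzenesulfinate to give tributyl[(2S,3R)-2-Ar2-3-Ar1-2,3-dihydrofuran-5-yl]stannane F3. Tin–lithium exchange (n-BuLi, THF, −78 °C) then gives 12 regiospecifically, and Cr(CO)6 and Me3OBF4 complete the way to 14 as in step 7.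

2. Step 8. What may go wrong: insertion of the alkyne in the reverse orientation, or diversion of the vinylcarbene and ketene intermediates (cyclopentannulation without CO, reaction at the propargylic acetal), so that the acetal-bearing phenol does not form cleanly. The fallback sets out from 14 and comes back at 20. The benzannulation is run with ethynyltrimethylsilane, whose orientation no longer matters, to give the (2S,3S)-7-methoxy-5-(trimethylsilyl)benzofuran-4-ol F4 (any 6-silyl or O-silyl isomer converges in the next operation). Protodesilylation with CF3CO2H in CH2Cl2 gives the 5,6-unsubstituted (2S,3S)-7-methoxybenzofuran-4-ol F5. Magnesium-mediated ortho-formylation (MgCl2, Et3N, paraformaldehyde, MeCN, reflux) can only attack C5, the single free position ortho to the C4 hydroxyl, and gives the 4-hydroxy-7-methoxy-5-carbaldehyde F6. Oxidation with PhI(OAc)2 in aqueous MeCN gives the formyl quinone F7, which is reduced in the same flask with Na2S2O4 to 20.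

3. Step 6. What may go wrong: slow ring closure onto the enol ether, with ruthenium-hydride double-bond migration or loss of the catalyst as an unreactive alkoxycarbene. The fallback sets out from 9 and comes back at 11. Hydroboration of the vinyl group (9-BBN, THF; then H2O2, aq. NaOAc) gives the (1S,2R)-butane-1,4-diol F8. Selective oxidation at the primary alcohol with TEMPO/PhI(OAc)2 runs through the lactol to the trans-(4R,5S)-4-Ar1-5-Ar2-γ-butyrolactone F9. Reduction with i-Bu2AlH (CH2Cl2, −78 °C) gives the lactol F10. Dehydration through the anomeric mesylate (MsCl, Et3N, CH2Cl2, then reflux) gives 11.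

**Further compounds**

F1 | step 7 | (4R,5S)-5-[3,5-bis(triisopropylsilyloxy)phenyl]-2-(phenylsulfonyl)-4-[4-(triisopropylsilyloxy)phenyl]tetrahydrofuran (epimers at C2) | O=S(=O)(c1ccccc1)C1C[C@H](c2ccc(O[Si](C(C)C)(C(C)C)C(C)C)cc2)[C@@H](c2cc(O[Si](C(C)C)(C(C)C)C(C)C)cc(O[Si](C(C)C)(C(C)C)C(C)C)c2)O1
F2 | step 7 | tributyl[(4R,5S)-5-Ar2-2-(phenylsulfonyl)-4-Ar1-tetrahydrofuran-2-yl]stannane | CCCC[Sn](CCCC)(CCCC)C1(S(=O)(=O)c2ccccc2)C[C@H](c2ccc(O[Si](C(C)C)(C(C)C)C(C)C)cc2)[C@@H](c2cc(O[Si](C(C)C)(C(C)C)C(C)C)cc(O[Si](C(C)C)(C(C)C)C(C)C)c2)O1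
F3 | step 7 | tributyl[(2S,3R)-2-Ar2-3-Ar1-2,3-dihydrofuran-5-yl]stannane | CCCC[Sn](CCCC)(CCCC)C1=C[C@H](c2ccc(O[Si](C(C)C)(C(C)C)C(C)C)cc2)[C@@H](c2cc(O[Si](C(C)C)(C(C)C)C(C)C)cc(O[Si](C(C)C)(C(C)C)C(C)C)c2)O1
F4 | step 8 | (2S,3S)-2-Ar2-7-methoxy-3-Ar1-5-(trimethylsilyl)-2,3-dihydro-1-benzofuran-4-ol | C[Si](C)(C)c1cc(OC)c2c(c1O)[C@H](c1ccc(O[Si](C(C)C)(C(C)C)C(C)C)cc1)[C@@H](c1cc(O[Si](C(C)C)(C(C)C)C(C)C)cc(O[Si](C(C)C)(C(C)C)C(C)C)c1)O2
F5 | step 8 | (2S,3S)-2-Ar2-7-methoxy-3-Ar1-2,3-dihydro-1-benzofuran-4-ol | Oc1ccc(OC)c2c1[C@H](c1ccc(O[Si](C(C)C)(C(C)C)C(C)C)cc1)[C@@H](c1cc(O[Si](C(C)C)(C(C)C)C(C)C)cc(O[Si](C(C)C)(C(C)C)C(C)C)c1)O2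
F6 | step 8 | (2S,3S)-2-Ar2-4-hydroxy-7-methoxy-3-Ar1-2,3-dihydro-1-benzofuran-5-carbaldehyde | O=Cc1cc(OC)c2c(c1O)[C@H](c1ccc(O[Si](C(C)C)(C(C)C)C(C)C)cc1)[C@@H](c1cc(O[Si](C(C)C)(C(C)C)C(C)C)cc(O[Si](C(C)C)(C(C)C)C(C)C)c1)O2
F7 | step 8 | (2S,3S)-2-Ar2-4,7-dioxo-3-Ar1-2,3,4,7-tetrahydro-1-benzofuran-5-carbaldehyde | O=CC1=CC(=O)C2=C(C1=O)[C@H](c1ccc(O[Si](C(C)C)(C(C)C)C(C)C)cc1)[C@@H](c1cc(O[Si](C(C)C)(C(C)C)C(C)C)cc(O[Si](C(C)C)(C(C)C)C(C)C)c1)O2
F8 | step 6 | (1S,2R)-1-[3,5-bis(triisopropylsilyloxy)phenyl]-2-[4-(triisopropylsilyloxy)phenyl]butane-1,4-diol | OCC[C@H](c1ccc(O[Si](C(C)C)(C(C)C)C(C)C)cc1)[C@@H](c1cc(O[Si](C(C)C)(C(C)C)C(C)C)cc(O[Si](C(C)C)(C(C)C)C(C)C)c1)O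
F9 | step 6 | (4R,5S)-5-[3,5-bis(triisopropylsilyloxy)phenyl]-4-[4-(triisopropylsilyloxy)phenyl]dihydrofuran-2(3H)-one | O=C1C[C@H](c2ccc(O[Si](C(C)C)(C(C)C)C(C)C)cc2)[C@@H](c2cc(O[Si](C(C)C)(C(C)C)C(C)C)cc(O[Si](C(C)C)(C(C)C)C(C)C)c2)O1
F10 | step 6 | (4R,5S)-5-[3,5-bis(triisopropylsilyloxy)phenyl]-4-[4-(triisopropylsilyloxy)phenyl]tetrahydrofuran-2-ol (anomers) | OC1C[C@H](c2ccc(O[Si](C(C)C)(C(C)C)C(C)C)cc2)[C@@H](c2cc(O[Si](C(C)C)(C(C)C)C(C)C)cc(O[Si](C(C)C)(C(C)C)C(C)C)c2)O1
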